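**Strategy.** The route rests on disconnecting the seven-membered ring of the dauc-8-ene core (daucane numbering) at C7–C8 and C5–C1. This gives a 2-silyloxyallyl cation (C5–C6–C7, oxygen on C6) and a diene (C8=C9–C10=C1), linked through C2–C3–C4. An intramolecular (4+3) cycloaddition of an acyclic epoxy enol silane closes the five- and the seven-membered ring at once, sets the quaternary C1 and the trans ring fusion, and leaves the epoxide oxygen as the tertiary C4–OH. The precursor is a (2E,4E)-diene carrying a silyloxy carbinol (C2) and a trisubstituted epoxide (C4–C5) bonded to a 2-silyloxyvinyl group. The C9=C10 alkene is later transposed to C8=C9 with oxygen at C10.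

Key step: step 12

Remark: the SMILES is read as a trans-fused daucane with two angelate ((Z)-2-methylbut-2-enoate) esters. Daucane numbers are used throughout, also for the carbons of acyclic intermediates: C1 quaternary ring-fusion carbon bearing CH3-15; C2 (CHO), C3 (CH2), C4 (isopropyl carbinol), C5 (ring-fusion CH); C6 (CHO), C7 (CH2), C8 (bears CH3-14), C9, C10 (CHO). "Syn" and "anti" refer to the face relative to CH3-15.

**Step 1**
Reactants: 1 (E)-but-2-enal; 2 2-(triphenyl-λ5-phosphanylidene)propanal
Product: 3 (2E,4E)-2-methylhexa-2,4-dienal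
Conditions: toluene, 80 °C
Reagents that add atoms: none
Why: Wittig olefination with the formyl-stabilised ylide should give the (E)-trisubstituted enal (CHO trans to the chain, the later C1=C10 geometry), the existing (E)-alkene being untouched.

**Step 2**
Reactants: 3 (2E,4E)-2-methylhexa-2,4-dienal; 4 allenylboronic acid pinacol ester
Product: 5 (4R,5E,7E)-5-methylnona-5,7-dien-1-yn-4-ol
Conditions: (R)-TRIP ((R)-3,3′-bis(2,4,6-triisopropylphenyl)-1,1′-binaphthyl-2,2′-diyl hydrogen phosphate, 5 mol%), 4 Å MS, toluene, 0 °C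
Reagents that add atoms: none
Why: Chiral phosphoric acid-catalysed propargylation (SE2′ transfer from the allenylboronate through a six-membered transition state) should set C2 as (R) by Re-face attack, as expected by analogy with aryl and alkenyl aldehydes; the antipodal acid would be used if the sense proved reversed.

**Step 3**
Reactants: 5 (4R,5E,7E)-5-methylnona-5,7-dien-1-yn-4-ol
Product: 6 tert-butyldimethylsilyl ether of 5
Conditions: TBSCl, imidazole, DMF, 25 °C
Reagents that add atoms: tert-butyldimethylsilyl chloride, C[Si](C)(Cl)C(C)(C)C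
Why: Standard silylation of the secondary alcohol masks C2–OH through to the last step.

**Step 4**
Reactants: 6 tert-butyldimethylsilyl ether of 5
Product: 8 methyl (5R,6E,8E)-5-(tert-butyldimethylsilyloxy)-6-methyldeca-6,8-dien-2-ynoate, via lithium acetylide 7 (not isolated)
Conditions: n-BuLi, THF, −78 °C; then ClCO2Me, −78 → 0 °C
Reagents that add atoms: methyl chloroformate, COC(=O)Cl
Why: Deprotonation of the terminal alkyne and C-acylation of the acetylide with the chloroformate gives the ynoate (adds C6).

**Step 5**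
Reactants: 8 methyl (5R,6E,8E)-5-(tert-butyldimethylsilyloxy)-6-methyldeca-6,8-dien-2-ynoate
Product: 9 methyl (2E,5R,6E,8E)-5-(tert-butyldimethylsilyloxy)-6-methyl-3-(propan-2-yl)deca-2,6,8-trienoate
Conditions: i-PrMgCl (2.2 equiv), CuI (1.1 equiv), THF, −78 °C; then 8; MeOH, −78 °C
Reagents that add atoms: isopropylmagnesium chloride, CC(C)[Mg]Cl
Why: Syn-carbocupration (conjugate addition) of the ynoate, with cold protonation of the alkenyl copper with retention, should place the isopropyl group trans and the C3 methylene cis to the ester.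

**Step 6**
Reactants: 9 methyl (2E,5R,6E,8E)-5-(tert-butyldimethylsilyloxy)-6-methyl-3-(propan-2-yl)deca-2,6,8-trienoate
Product: 10 (2E,5R,6E,8E)-5-(tert-butyldimethylsilyloxy)-6-methyl-3-(propan-2-yl)deca-2,6,8-trien-1-ol
Conditions: iBu2AlH, CH2Cl2, −78 °C
Reagents that add atoms: none
Why: 1,2-Reduction of the enoate by the aluminium hydride gives the allylic alcohol without touching the alkene geometry or the silyl ether.

**Step 7**
Reactants: 10 (2E,5R,6E,8E)-5-(tert-butyldimethylsilyloxy)-6-methyl-3-(propan-2-yl)deca-2,6,8-trien-1-ol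
Product: 11 {(2R,3R)-3-[(2R,3E,5E)-2-(tert-butyldimethylsilyloxy)-3-methylhepta-3,5-dien-1-yl]-3-(propan-2-yl)oxiran-2-yl}methanol
Conditions: Ti(OiPr)4, D-(−)-diethyl tartrate, t-BuOOH, 4 Å MS, CH2Cl2, −20 °C
Reagents that add atoms: tert-butyl hydroperoxide, CC(C)(C)OO
Why: Sharpless asymmetric epoxidation is specific for the free allylic alcohol (the diene is untouched) and, by the usual face rule for the D-tartrate, should set C4 and C5 as (3R,2R) under reagent control.

**Step 8**
Reactants: 11 epoxy alcohol
Product: 12 (2S,3R)-3-[(2R,3E,5E)-2-(tert-butyldimethylsilyloxy)-3-methylhepta-3,5-dien-1-yl]-3-(propan-2-yl)oxirane-2-carbaldehyde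
Conditions: Dess–Martin periodinane, pyridine, CH2Cl2, 0 °C
Reagents that add atoms: none
Why: Buffered Dess–Martin oxidation gives the epoxy aldehyde without opening the acid-sensitive trisubstituted epoxide.

**Step 9**
Reactants: 12 epoxy aldehyde
Product: 13 1-{(2R,3R)-3-[(2R,3E,5E)-2-(tert-butyldimethylsilyloxy)-3-methylhepta-3,5-dien-1-yl]-3-(propan-2-yl)oxiran-2-yl}ethan-1-ol (both carbinol epimers)
Conditions: MeMgBr, THF, −78 °C
Reagents that add atoms: methylmagnesium bromide, C[Mg]Br
Why: Grignard addition to the aldehyde at low temperature adds C7; the new carbinol centre is of no consequence because it is oxidised in step 10.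

**Step 10**
Reactants: 13 epoxy carbinol
Product: 14 1-{(2S,3R)-3-[(2R,3E,5E)-2-(tert-butyldimethylsilyloxy)-3-methylhepta-3,5-dien-1-yl]-3-(propan-2-yl)oxiran-2-yl}ethan-1-one
Conditions: Dess–Martin periodinane, pyridine, CH2Cl2, 0 → 25 °C
Reagents that add atoms: none
Why: Dess–Martin oxidation of the secondary alcohol gives the α,β-epoxy methyl ketone.

**Step 11**
Reactants: 14 epoxy methyl ketone
Product: 15 triethylsilyl enol ether of 14 (2-silyloxyvinyl epoxide)
Conditions: Et3SiOTf (1.2 equiv), Et3N (2 equiv), CH2Cl2, −78 °C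
Reagents that add atoms: triethylsilyl trifluoromethanesulfonate, CC[Si](CC)(CC)OS(=O)(=O)C(F)(F)F
Why: Soft enolisation (silyl triflate and amine) gives the enol silane on the methyl side only, because enolisation towards C5 would place an sp2 carbon in the oxirane.

**Step 12**
Reactants: 15 epoxy enol silane
Product: 16 trans-fused cycloadduct 2-(tert-butyldimethylsilyloxy)-4-(triethylsilyloxy)dauc-9-en-6-one
Conditions: Et3SiOTf (10 mol%), CH2Cl2, −78 °C; aqueous NaHCO3
Reagents that add atoms: none
Why: Et3SiOTf silylates the epoxide oxygen, the C5–O bond opens with assistance of the enol silane (incipient 2-silyloxyallyl cation), the tethered diene adds across C5 and C7, and the silyl group of the resulting silyloxocarbenium ion passes to the next epoxide, which is the known silyl-triflate-catalysed intramolecular (4+3) cycloaddition of epoxy enol silanes with dienes. The five-membered ring closes by attack of diene carbon C1 on epoxide carbon C5 in the 5-endo mode of epoxide opening (both oxirane carbons in the ring, oxygen left on C4), allowed because C5 is an allylic cationic centre, and the seven-membered ring closes by bonding of enol-silane carbon C7 to the allyl-cation terminus C8 (7-endo). C5 is set by backside attack anti to the leaving oxygen (inversion), which puts H-5 cis to the isopropyl group and C6 cis to the C4 oxygen, an outcome the free cation should also favour because the smaller OSiEt3 rather than the isopropyl group then faces the enol silane. The quaternary C1 is set relative to C5 by the (E) geometry of the C1=C10 bond (tether outside, CH3 inside) reacting in the extended, chair-like arrangement with the cation in its W form (C4 syn to OSiEt3), which places CH3-15 anti to H-5 (trans fusion), and C8 is set by suprafacial addition to the (E)-propenyl terminus (CH3-14 anti to CH3-15). The step needs (4+3) over (3+2) closure and the extended over the compact approach: the three-atom tether fixes the regiochemistry, allylic strain keeps C4 syn to OSiEt3, the bulky OSiEt3 group avoids the diene face, C2–H eclipses the diene with C2–OSi anti to the incoming cation, and the non-polar medium at −78 °C disfavours a long-lived open cation.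

**Step 13**
Reactants: 16 cycloadduct ketone
Product: 17 2-(tert-butyldimethylsilyloxy)-4-(triethylsilyloxy)dauc-9-en-6-ol (C6–OH anti to CH3-15)
Conditions: Li, NH3(l), THF, t-BuOH (2 equiv), −78 °C; solid NH4Cl at −78 °C
Reagents that add atoms: none
Why: Dissolving-metal reduction works under thermodynamic control and should give the equatorial C6 alcohol, because the axial epimer suffers syn-axial strain with CH3-15 and the C4 silyloxy group; silyl ethers and the isolated alkene are inert.

**Step 14**
Reactants: 17 C6 alcohol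
Product: 18 9,10-epoxide of 17 (oxirane anti to CH3-15)
Conditions: mCPBA, CH2Cl2, 0 °C
Reagents that add atoms: 3-chloroperoxybenzoic acid, OOC(=O)c1cccc(Cl)c1
Why: Prilezhaev epoxidation of the only alkene should occur on the face anti to the pseudo-axial CH3-15 on the adjacent quaternary C1 (CH3-14 is pseudo-equatorial), which fixes the C10–O configuration.

**Step 15**
Reactants: 18 9,10-epoxide
Product: 21 2-(tert-butyldimethylsilyloxy)-4-(triethylsilyloxy)dauc-8-ene-6,10-diol, via hydroxy selenide 19 (not isolated), via selenoxide 20 (not isolated)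
Conditions: PhSeSePh, NaBH4, EtOH, 70 °C; then THF, 30% H2O2, 0 → 25 °C
Reagents that add atoms: none
Why: Epoxide-to-allylic-alcohol transposition by the selenide/selenoxide route: PhSe− opens the epoxide trans-diaxially at the less hindered C9 (C10 is neopentylic), and syn-selenoxide elimination towards the cis H-8 (away from the carbinol carbon) gives the C8=C9 alkene with the C10–O bond unchanged.

**Step 16**
Reactants: 21 6,10-diol; 22 angelic acid ((Z)-2-methylbut-2-enoic acid)
Product: 24 6,10-di-O-angeloyl-2-(tert-butyldimethylsilyloxy)-4-(triethylsilyloxy)dauc-8-ene, via mixed anhydride 23 (not isolated)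
Conditions: 22 (6 equiv), 2,4,6-trichlorobenzoyl chloride, Et3N, toluene, 25 °C; then 21, 80 °C
Reagents that add atoms: none
Why: Yamaguchi-type esterification through the mixed anhydride without a nucleophilic catalyst acylates both secondary alcohols without Z-to-E isomerisation of the angelate and without alkoxide formation (no silyl migration), while C2–OH and C4–OH stay masked.

**Step 17**
Reactants: 24 bis-angelate bis-silyl ether
Product: 25 6,10-bis(angeloyloxy)dauc-8-ene-2,4-diol (target)
Conditions: HF·pyridine, pyridine, THF, 0 → 25 °C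
Reagents that add atoms: none
Why: Fluoride cleavage of both silyl ethers under mildly acidic conditions frees C2–OH and C4–OH without acyl migration or ester cleavage.

**Compound list**

1 | (E)-but-2-enal | C/C=C/C=O | starting material
2 | 2-(triphenyl-λ5-phosphanylidene)propanal | CC(C=O)=P(c1ccccc1)(c1ccccc1)c1ccccc1 | starting material
3 | (2E,4E)-2-methylhexa-2,4-dienal | C/C=C/C=C(\C)C=O | intermediate
4 | allenylboronic acid pinacol ester | C=C=CB1OC(C)(C)C(C)(C)O1 | starting material
5 | (4R,5E,7E)-5-methylnona-5,7-dien-1-yn-4-ol | C/C=C/C=C(\C)[C@H](O)CC#C | intermediate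
6 | tert-butyldimethylsilyl ether of 5 | C/C=C/C=C(\C)[C@H](O[Si](C)(C)C(C)(C)C)CC#C | intermediate
7 | lithium acetylide of 6 (not isolated) | C/C=C/C=C(\C)[C@H](O[Si](C)(C)C(C)(C)C)CC#C[Li] | intermediate
8 | methyl (5R,6E,8E)-5-(tert-butyldimethylsilyloxy)-6-methyldeca-6,8-dien-2-ynoate | C/C=C/C=C(\C)[C@H](O[Si](C)(C)C(C)(C)C)CC#CC(=O)OC | intermediate
9 | methyl (2E,5R,6E,8E)-5-(tert-butyldimethylsilyloxy)-6-methyl-3-(propan-2-yl)deca-2,6,8-trienoate (ester cis to the C3 methylene) | C/C=C/C=C(\C)[C@H](O[Si](C)(C)C(C)(C)C)C/C(C(C)C)=C\C(=O)OC | intermediate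
10 | (2E,5R,6E,8E)-5-(tert-butyldimethylsilyloxy)-6-methyl-3-(propan-2-yl)deca-2,6,8-trien-1-ol | C/C=C/C=C(\C)[C@H](O[Si](C)(C)C(C)(C)C)C/C(C(C)C)=C\CO | intermediate
11 | {(2R,3R)-3-[(2R,3E,5E)-2-(tert-butyldimethylsilyloxy)-3-methylhepta-3,5-dien-1-yl]-3-(propan-2-yl)oxiran-2-yl}methanol | C/C=C/C=C(\C)[C@H](O[Si](C)(C)C(C)(C)C)C[C@]1(C(C)C)O[C@@H]1CO | intermediate
12 | (2S,3R)-epoxy aldehyde from 11 (same geometry, CHO in place of CH2OH) | C/C=C/C=C(\C)[C@H](O[Si](C)(C)C(C)(C)C)C[C@]1(C(C)C)O[C@@H]1C=O | intermediate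
13 | 1-hydroxyethyl epoxide from 12 (carbinol epimers) | C/C=C/C=C(\C)[C@H](O[Si](C)(C)C(C)(C)C)C[C@]1(C(C)C)O[C@@H]1C(C)O | intermediate
14 | (2S,3R)-epoxy methyl ketone (acetyl cis to the C3 methylene, trans to isopropyl) | C/C=C/C=C(\C)[C@H](O[Si](C)(C)C(C)(C)C)C[C@]1(C(C)C)O[C@@H]1C(C)=O | intermediate
15 | triethylsilyl enol ether of 14 | C/C=C/C=C(\C)[C@H](O[Si](C)(C)C(C)(C)C)C[C@]1(C(C)C)O[C@@H]1C(=C)O[Si](CC)(CC)CC | intermediate
16 | 2-(tert-butyldimethylsilyloxy)-4-(triethylsilyloxy)dauc-9-en-6-one; H-5, isopropyl and CH3-14 anti, C2–O and C4–O syn to CH3-15 | O=C1C[C@@H](C)C=C[C@@]2(C)[C@H](O[Si](C)(C)C(C)(C)C)C[C@@](O[Si](CC)(CC)CC)(C(C)C)[C@H]12 | intermediate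
17 | 6-alcohol of 16, C6–OH anti to CH3-15 | O[C@H]1C[C@@H](C)C=C[C@@]2(C)[C@H](O[Si](C)(C)C(C)(C)C)C[C@@](O[Si](CC)(CC)CC)(C(C)C)[C@H]12 | intermediate
18 | 9,10-epoxide of 17, oxirane anti to CH3-15 | O[C@H]1C[C@@H](C)[C@H]3O[C@H]3[C@@]2(C)[C@H](O[Si](C)(C)C(C)(C)C)C[C@@](O[Si](CC)(CC)CC)(C(C)C)[C@H]12 | intermediate
19 | 9-(phenylselanyl)-6,10-diol (Se syn, C10–OH anti to CH3-15; not isolated) | O[C@H]1C[C@@H](C)[C@H]([Se]c3ccccc3)[C@@H](O)[C@@]2(C)[C@H](O[Si](C)(C)C(C)(C)C)C[C@@](O[Si](CC)(CC)CC)(C(C)C)[C@H]12 | intermediate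
20 | selenoxide of 19 (not isolated) | O[C@H]1C[C@@H](C)[C@H]([Se](=O)c3ccccc3)[C@@H](O)[C@@]2(C)[C@H](O[Si](C)(C)C(C)(C)C)C[C@@](O[Si](CC)(CC)CC)(C(C)C)[C@H]12 | intermediate
21 | 2-(tert-butyldimethylsilyloxy)-4-(triethylsilyloxy)dauc-8-ene-6,10-diol, both OH anti to CH3-15 | O[C@H]1CC(C)=C[C@@H](O)[C@@]2(C)[C@H](O[Si](C)(C)C(C)(C)C)C[C@@](O[Si](CC)(CC)CC)(C(C)C)[C@H]12 | intermediate
22 | angelic acid, (Z)-2-methylbut-2-enoic acid | C/C=C(/C)C(=O)O | starting material
23 | angelic 2,4,6-trichlorobenzoic anhydride (not isolated) | C/C=C(/C)C(=O)OC(=O)c1c(Cl)cc(Cl)cc1Cl | intermediate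
24 | 6,10-di-O-angeloyl derivative of 21 | C/C=C(/C)C(=O)O[C@H]1CC(C)=C[C@@H](OC(=O)/C(C)=C\C)[C@@]2(C)[C@H](O[Si](C)(C)C(C)(C)C)C[C@@](O[Si](CC)(CC)CC)(C(C)C)[C@H]12 | intermediate
25 | 6,10-bis(angeloyloxy)dauc-8-ene-2,4-diol (trans-fused; C2–OH and C4–OH syn, both esters, H-5 and isopropyl anti to CH3-15) | C/C=C(/C)C(=O)O[C@H]1CC(C)=C[C@@H](OC(=O)/C(C)=C\C)[C@@]2(C)[C@H](O)C[C@@](O)(C(C)C)[C@H]12 | target

**Totals.** Total step count: 17. Longest linear sequence: 17 steps (1 and 2 to 25); 4 and 22 enter at steps 2 and 16.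

**Steps most likely to fail**

1. Step 12. The inside methyl on C1 disfavours the s-cis diene, so the allyl cation formed after C5–C1 bonding may close at C10 ((3+2) pathway) or lose a proton; reaction through the compact arrangement would give cis fusion. The fallback sets out from 14 and comes back at 16, and generates a metal-bound oxyallyl cation under basic conditions instead of the silyl-cationic chain. Chloride opening of the epoxy ketone at the carbonyl-activated C5 (LiCl, AcOH, THF) would give the α-chloro-β-hydroxy ketone F1. Silylation (Et3SiOTf, 2,6-lutidine) would give its triethylsilyl ether F2. Dehydrochlorination with Et3N and LiClO4 in Et2O then generates the oxyallyl cation, whose intramolecular (4+3) cycloaddition, a known reaction of α-halo ketones with tethered dienes, should give 16; here C5 is set by the transition-state preference alone.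

2. Step 13. Protonation may not reach the thermodynamic epimer, the lithium alkoxide may take over the C4 silyl group, or the β-silyloxy ketone may eliminate. The fallback sets out from 16 and comes back at 17, and uses hydroxyl-directed hydride delivery. Selective cleavage of the tertiary triethylsilyl ether (HF·pyridine, pyridine, THF, 0 °C) would give the β-hydroxy ketone F3. Evans–Saksena reduction (Me4NBH(OAc)3, MeCN/AcOH, −20 °C) should deliver hydride from the C4–O face, which lies on the CH3-15 side of the C6 carbonyl, to give the diol F4 with C6–OH anti to CH3-15. Bis-silylation (Et3SiOTf, 2,6-lutidine) would give the bis(triethylsilyl) ether F5, and PPTS in MeOH at 0 °C should cleave only the secondary C6 silyl ether to return 17.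

3. Step 16. Acylation of the neopentylic allylic C10–OH may stall, and forcing may isomerise angelate to tiglate. The fallback sets out from 21 and comes back at 24, and builds the Z-alkene on the substrate. Esterification of both alcohols with 2-(diphenoxyphosphoryl)propanoic acid (DCC, DMAP, CH2Cl2) would give the bis-phosphonate F6. A Z-selective Horner–Wadsworth–Emmons olefination of the diaryl phosphonate with acetaldehyde (NaH, THF, −78 °C) should then form both angelate units and give 24.

**Further compounds**

F1 | step 12 | α-chloro-β-hydroxy ketone from 14 (Cl at C5, OH at C4) | C/C=C/C=C(\C)[C@H](O[Si](C)(C)C(C)(C)C)C[C@@](O)(C(C)C)[C@@H](Cl)C(C)=O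
F2 | step 12 | triethylsilyl ether of F1 | C/C=C/C=C(\C)[C@H](O[Si](C)(C)C(C)(C)C)C[C@@](O[Si](CC)(CC)CC)(C(C)C)[C@@H](Cl)C(C)=O
F3 | step 13 | 2-(tert-butyldimethylsilyloxy)-4-hydroxydauc-9-en-6-one | O=C1C[C@@H](C)C=C[C@@]2(C)[C@H](O[Si](C)(C)C(C)(C)C)C[C@@](O)(C(C)C)[C@H]12
F4 | step 13 | 2-(tert-butyldimethylsilyloxy)dauc-9-ene-4,6-diol (C6–OH anti to CH3-15) | O[C@H]1C[C@@H](C)C=C[C@@]2(C)[C@H](O[Si](C)(C)C(C)(C)C)C[C@@](O)(C(C)C)[C@H]12
F5 | step 13 | 4,6-bis(triethylsilyl) ether of F4 | CC[Si](CC)(CC)O[C@H]1C[C@@H](C)C=C[C@@]2(C)[C@H](O[Si](C)(C)C(C)(C)C)C[C@@](O[Si](CC)(CC)CC)(C(C)C)[C@H]12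
F6 | step 16 | 6,10-bis[2-(diphenoxyphosphoryl)propanoate] of 21 | CC(P(=O)(Oc3ccccc3)Oc3ccccc3)C(=O)O[C@H]1CC(C)=C[C@@H](OC(=O)C(C)P(=O)(Oc3ccccc3)Oc3ccccc3)[C@@]2(C)[C@H](O[Si](C)(C)C(C)(C)C)C[C@@](O[Si](CC)(CC)CC)(C(C)C)[C@H]12
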